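Read the constants first: the product-forming step and the decomposition are both first order in coupling partner, so c(coupling partner) cancels from their ratio.

in all of them: substrate 0.25 M; precatalyst 1.8 mM
- beta: coupling partner 0.325 M; time 40 s; plug flow through a tube for 40 s, no back-mixing
- gamma: coupling partner 0.325 M (fed, over 32.0 s); time 40 s; a stirred flask in which coupling partner is dosed at a steady rate over 32.0 s without added volume, worked up at 40 s
- alpha: coupling partner 0.325 M; one stirred flow tank at steady state, fed with the mixture as stated, mean residence time 40 s
- eta: coupling partner 0.325 M; time 40 s; a closed flask charged with all of it at once and left for 40 s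

    substrate + free catalyst → free catalyst + open intermediate (k1 = 180 M⁻¹ s⁻¹)
    free catalyst + open intermediate ⇌ catalyst intermediate (K2 = 11 M⁻¹, k2 = 66 M⁻¹ s⁻¹)
    coupling partner + catalyst intermediate → free catalyst + product (k3 = 180 M⁻¹ s⁻¹)
    coupling partner + precatalyst → free catalyst + spent reagent (k4 = 3.9 M⁻¹ s⁻¹)
    coupling partner → decomposed reagent (k5 = 0.042 s⁻¹)

1. the set-up with the highest amount of product at the outlet or at the end, in percent of the substrate put in ("none" if the first two lie within 2 percentage points) (beta / gamma / alpha / eta / none)
2. amount of product at the outlet or at the end, in percent of the substrate put in, beta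
3. amount of product at the outlet or at the end, in percent of the substrate put in, gamma
4. amount of product at the outlet or at the end, in percent of the substrate put in, alpha
5. amount of product at the outlet or at the end, in percent of the substrate put in, eta

- the stated concentrations are those of everything mixed, before any reaction; amounts are the same in each set-up
- the feed brings no volume worth counting
- run time (beta): 40 s

That ratio is the selectivity factor S = 180 M⁻¹ s⁻¹ × c(catalyst intermediate) / 0.042 s⁻¹, coupling partner turned into product per coupling partner decomposed. With the catalyst charge wholly as catalyst intermediate it reaches its ceiling:

ceiling = 180 M⁻¹ s⁻¹ × 1.8 mM / 0.042 s⁻¹ = 7.71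

Apply the bench rule: 1.30 equivalents cover the substrate while decomposition stays within the excess. Neglecting the spent reagent, less than the excess, that demands:

needed S = 0.25 M / (0.325 M − 0.25 M) = 3.33, a catalyst intermediate share of 43.2 %

Now find the border for a flask charged at once. Activation and opening have half-lives of 0.547 s and 2.14 s, both shorter than the 17 s of decomposition, so take the substrate charge as open intermediate. Capture, reversal and the product step then give:

share = 16.5 s⁻¹ / (16.5 s⁻¹ + 6.00 s⁻¹ + 58.5 s⁻¹) = 20.4 %

S at the start = 1.57

This is less than the needed S, so the rule fails for eta and for beta, whose plug of liquid is a closed flask travelling. Holding the starting S gives 79.4 % product for both. Solve instead for the level at which S meets the need: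

c× = (16.5 s⁻¹ × (ceiling / needed S − 1) − 6.00 s⁻¹) / 180 M⁻¹ s⁻¹ = 0.0871 M

Call this the crossing level of coupling partner: above it, with the substrate charge open, decomposition costs more than the excess pays. The charge stands above it, while gamma starts without coupling partner and is fed 0.0102 M s⁻¹. Rank gamma above eta; this reckoning gives no figure for gamma or alpha.

The forecast gives 73 % for beta, 82 % for gamma, 62 % for alpha and 73 % for eta, which is under the 79.4 % reckoned here for eta, and picks gamma, holding that “Dosing keeps the coupling partner low”.

The simulation gives 73.7 % for beta, 78.3 % for gamma, 62.1 % for alpha and 73.7 % for eta, so gamma leads.

In gamma at 20.0 s, coupling partner stands at 0.0667 M, under the crossing level of 0.0871 M, but that level was reckoned with the whole substrate charge open, and 58.3 % of the substrate is open intermediate then; catalyst intermediate is 34.3 % of the catalyst charged, under the needed 43.2 %. Carry the reckoning to the neighbour of gamma charged with 0.81 M of coupling partner, 3.24 equiv. Its needed S falls to 0.446, and its crossing level rises to 1.46 M, above its whole charge. That flask gives 94.7 % product, with 27 % of its coupling partner still unbound at 40.0 s.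

The numbers were drawn at random within sensible limits; the rest is arithmetic.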